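**Retrosynthetic overview**
1. Ring labels: A is the arene and B the pyranone of the 6-linked coumarin. C is the arene and D the pyranone of the 8'-linked coumarin. The last step is a double O-methylation at 4'-OH and 7'-OH.
2. Ring D is opened at C4'–C4a' (Friedel–Crafts) and then at the key bond O1'–C2'. That aryl ester C–O bond is made by catalytic atroposelective mono-O-malonylation of a mirror-symmetric 2-aryl-orcinol, and this step sets the axis.
3. The prochiral diol comes from dehydrogenative aromatisation of a 2-aryl-5-methylcyclohexane-1,3-dione. The dione comes from Pd-catalysed α-arylation with 6-bromosiderin, so the biaryl C–C bond is made with no stereochemical demand.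
4. 6-Bromosiderin comes from 2-bromo-3,5-dimethoxytoluene by acetylation with ortho-demethylation, carbonate annulation and O-methylation.
5. Order of rings: A (bought), then B, then C (aromatised), then D.

Assumption: the given SMILES carries no axis descriptor and SMILES cannot encode a biaryl axis, so I take the natural (M) atropisomer (desertorin C) as the target and give the descriptor in the names; the sense of induction of the new step cannot be known beforehand, so ECD comparison of 19 settles the choice between the two equally available HyperBTM enantiomers.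

**Step 1**
Reactants: 1 2-bromo-1,5-dimethoxy-3-methylbenzene; 2 acetyl chloride
Product: 4 1-(3-bromo-6-hydroxy-4-methoxy-2-methylphenyl)ethan-1-one, via dimethoxy ketone 3 (not isolated)
Conditions: AcCl (1.2 equiv), AlCl3 (2.5 equiv), CH2Cl2, 0 °C then 40 °C; 1 M HCl work-up
Reagents that add atoms: acetyl chloride CC(=O)Cl
Why: Friedel–Crafts acylation goes to the only C–H para to a methoxy group (next to the methyl) rather than the crowded site between the two methoxy groups, and AlCl3 chelated to the new ketone then cleaves only the ortho methyl ether.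

**Step 2**
Reactants: 4 1-(3-bromo-6-hydroxy-4-methoxy-2-methylphenyl)ethan-1-one; 5 diethyl carbonate
Product: 7 6-bromo-4-hydroxy-7-methoxy-5-methyl-2H-chromen-2-one, via keto ester 6 (not isolated)
Conditions: NaH (4 equiv), (EtO)2CO (5 equiv), toluene, 110 °C; aq. HCl
Reagents that add atoms: diethyl carbonate CCOC(=O)OCC
Why: Claisen condensation of the methyl ketone enolate with the carbonate, followed by lactonisation through the neighbouring phenoxide, is the standard 4-hydroxycoumarin synthesis, and the aryl bromide is inert to it.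

**Step 3**
Reactants: 7 6-bromo-4-hydroxy-7-methoxy-5-methyl-2H-chromen-2-one; 8 dimethyl sulfate
Product: 9 6-bromo-4,7-dimethoxy-5-methyl-2H-chromen-2-one (6-bromosiderin)
Conditions: Me2SO4 (1.3 equiv), K2CO3 (2 equiv), acetone, reflux
Reagents that add atoms: dimethyl sulfate COS(=O)(=O)OC
Why: In this Williamson-type O-methylation the hard electrophile with K2CO3 in acetone alkylates the 4-oxygen of the coumarin enolate rather than C3.

**Step 4**
Reactants: 9 6-bromosiderin; 10 5-methylcyclohexane-1,3-dione
Product: 11 2-(4,7-dimethoxy-5-methyl-2-oxo-2H-chromen-6-yl)-5-methylcyclohexane-1,3-dione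
Conditions: Pd(OAc)2 (5 mol%), XPhos (10 mol%), K3PO4 (2.5 equiv), 1,4-dioxane, 100 °C; acidic work-up
Reagents that add atoms: 5-methylcyclohexane-1,3-dione CC1CC(=O)CC(=O)C1
Why: In this palladium-catalysed α-arylation of a cyclic 1,3-dione enolate the bulky electron-rich XPhos permits oxidative addition and reductive elimination with 2,6-disubstituted aryl bromides, and the uncontrolled C2/C5 configuration and enol tautomerism do not matter because step 5 erases them.

**Step 5**
Reactants: 11 2-aryl-5-methylcyclohexane-1,3-dione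
Product: 12 6-(2,6-dihydroxy-4-methylphenyl)-4,7-dimethoxy-5-methyl-2H-chromen-2-one
Conditions: Pd/C (10 wt% palladium on carbon, 10 mol% Pd), triglyme, 190 °C, N2 sweep
Reagents that add atoms: none
Why: Acceptorless catalytic dehydrogenative aromatisation of a cyclohexane-1,3-dione to a resorcinol is driven by H2 loss and aromaticity, uses no halogenating or one-electron oxidant that would attack coumarin C3 or the new orcinol ring, and gives an achiral product whose mirror plane is the plane of ring A.

**Step 6**
Reactants: 12 prochiral diol; 13 3-tert-butoxy-3-oxopropanoic acid (mono-tert-butyl malonate); 14 pivaloyl chloride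
Product: 16 (M)-tert-butyl 2-(4,7-dimethoxy-5-methyl-2-oxo-2H-chromen-6-yl)-3-hydroxy-5-methylphenyl malonate, via mixed anhydride 15 (not isolated)
Conditions: 13 (1.25 equiv), PivCl (1.25 equiv), iPr2NEt (1.3 equiv), CH2Cl2, 0 °C, 20 min; then 12, HyperBTM [cis-3-isopropyl-2-phenyl-3,4-dihydro-2H-benzo[4,5]thiazolo[3,2-a]pyrimidine, 10 mol%, enantiomer chosen for the axial configuration of 16], iPr2NEt (1.3 equiv), CHCl3, −30 °C; cold dilute citric acid work-up
Reagents that add atoms: 3-tert-butoxy-3-oxopropanoic acid CC(C)(C)OC(=O)CC(=O)O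
Why: Proposed new method: catalytic atroposelective desymmetrising O-malonylation, in which the isothiourea is N-acylated at the unhindered malonyl carbonyl of 15 to give an acyl isothiouronium held planar by its 1,5-O···S contact; its acidic CH2 is reversibly deprotonated to a stabilised ammonium enolate that is re-protonated by a phenol OH of 12, so the aryloxide is born as a contact ion pair with the chiral acyl donor and collapses to the C–O bond faster than any free-ketene (racemic) pathway at −30 °C; the phenyl/isopropyl wall of the catalyst should admit only the OH that presents the flat 7-OMe edge of ring A and not the 5-Me/4-OMe peri edge, which fixes the (M) axis; the mismatched (P)-monoester should be consumed faster in a second acylation to the achiral bis-malonate and so raise the ee at some cost in yield; the electron-rich aryl ester formed is too poor an acyl donor to be re-activated, so the step is irreversible; the closest known reaction type is the isothiourea-catalysed acylative desymmetrisation/kinetic resolution of 2-arylresorcinol-type biaryl diols with simple branched aliphatic anhydrides, which has not been shown with a C–H-acidic, ketene-prone malonyl donor whose acyl group is kept as ring atoms (here the O1'–C2' bond plus C3' and C4' of ring D).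

**Step 7**
Reactants: 16 (M)-aryl tert-butyl malonate
Product: 18 (M)-4',7'-dihydroxy-4,7-dimethoxy-5,5'-dimethyl-2H,2'H-[6,8'-bichromene]-2,2'-dione, via malonic half acid 17 (not isolated)
Conditions: P2O5 in MeSO3H (1:10 w/w, Eaton's reagent), CH2Cl2, 0 to 20 °C, short time; ice-water quench
Reagents that add atoms: none
Why: Acidolysis of the tert-butyl ester and intramolecular Friedel–Crafts acylation (the aryl hydrogen malonate to 4-hydroxycoumarin cyclodehydration) can only strike the single free ortho carbon C4a', which lies para to the free OH and is activated enough to close at or below 20 °C, so ring closure outruns intermolecular acyl transfer and the tetra-ortho-substituted (M) axis is kept.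

**Step 8**
Reactants: 18 (M)-4',7'-diol; 8 dimethyl sulfate
Product: 19 (M)-4,4',7,7'-tetramethoxy-5,5'-dimethyl-2H,2'H-[6,8'-bichromene]-2,2'-dione (desertorin C)
Conditions: Me2SO4 (3 equiv), K2CO3 (4 equiv), acetone, 50 °C
Reagents that add atoms: dimethyl sulfate COS(=O)(=O)OC
Why: Williamson-type double O-methylation of the 7'-phenoxide and the 4'-coumarin enolate oxygen works exactly as in step 3, and 50 °C is far below the rotation barrier of the axis.

**Compound list**
1 | 2-bromo-1,5-dimethoxy-3-methylbenzene (2-bromo-3,5-dimethoxytoluene) | COc1cc(OC)c(Br)c(C)c1 | starting material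
2 | acetyl chloride | CC(=O)Cl | starting material
3 | 1-(3-bromo-4,6-dimethoxy-2-methylphenyl)ethan-1-one | CC(=O)c1c(C)c(Br)c(OC)cc1OC | intermediate (not isolated)
4 | 1-(3-bromo-6-hydroxy-4-methoxy-2-methylphenyl)ethan-1-one | CC(=O)c1c(C)c(Br)c(OC)cc1O | intermediate
5 | diethyl carbonate | CCOC(=O)OCC | starting material
6 | ethyl 3-(3-bromo-6-hydroxy-4-methoxy-2-methylphenyl)-3-oxopropanoate | CCOC(=O)CC(=O)c1c(C)c(Br)c(OC)cc1O | intermediate (not isolated)
7 | 6-bromo-4-hydroxy-7-methoxy-5-methyl-2H-chromen-2-one | COc1cc2oc(=O)cc(O)c2c(C)c1Br | intermediate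
8 | dimethyl sulfate | COS(=O)(=O)OC | starting material
9 | 6-bromo-4,7-dimethoxy-5-methyl-2H-chromen-2-one | COc1cc2oc(=O)cc(OC)c2c(C)c1Br | intermediate
10 | 5-methylcyclohexane-1,3-dione | CC1CC(=O)CC(=O)C1 | starting material
11 | 2-(4,7-dimethoxy-5-methyl-2-oxo-2H-chromen-6-yl)-5-methylcyclohexane-1,3-dione (drawn as diketone; mainly the racemic enol; C2/C5 configuration uncontrolled and erased in step 5) | COc1cc2oc(=O)cc(OC)c2c(C)c1C1C(=O)CC(C)CC1=O | intermediate
12 | 6-(2,6-dihydroxy-4-methylphenyl)-4,7-dimethoxy-5-methyl-2H-chromen-2-one (achiral, prochiral axis) | COc1cc2oc(=O)cc(OC)c2c(C)c1-c1c(O)cc(C)cc1O | intermediate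
13 | 3-tert-butoxy-3-oxopropanoic acid | CC(C)(C)OC(=O)CC(=O)O | starting material
14 | pivaloyl chloride | CC(C)(C)C(=O)Cl | starting material
15 | 3-tert-butoxy-3-oxopropanoic pivalic anhydride | CC(C)(C)OC(=O)CC(=O)OC(=O)C(C)(C)C | intermediate (not isolated)
16 | (M)-tert-butyl 2-(4,7-dimethoxy-5-methyl-2-oxo-2H-chromen-6-yl)-3-hydroxy-5-methylphenyl malonate | COc1cc2oc(=O)cc(OC)c2c(C)c1-c1c(O)cc(C)cc1OC(=O)CC(=O)OC(C)(C)C | intermediate
17 | (M)-3-[2-(4,7-dimethoxy-5-methyl-2-oxo-2H-chromen-6-yl)-3-hydroxy-5-methylphenoxy]-3-oxopropanoic acid | COc1cc2oc(=O)cc(OC)c2c(C)c1-c1c(O)cc(C)cc1OC(=O)CC(=O)O | intermediate (not isolated)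
18 | (M)-4',7'-dihydroxy-4,7-dimethoxy-5,5'-dimethyl-2H,2'H-[6,8'-bichromene]-2,2'-dione | COc1cc2oc(=O)cc(OC)c2c(C)c1-c1c(O)cc(C)c2c(O)cc(=O)oc12 | intermediate
19 | (M)-4,4',7,7'-tetramethoxy-5,5'-dimethyl-2H,2'H-[6,8'-bichromene]-2,2'-dione | COc1cc2oc(=O)cc(OC)c2c(C)c1-c1c(OC)cc(C)c2c(OC)cc(=O)oc12 | target

**Total step count:** 8. **Longest linear sequence:** 8 (1 to 19, fully linear).

**Three steps most likely to fail**

Step 6 is the new reaction. It could fail through a racemic ketene background reaction, weak discrimination between the Me and OMe flanks of ring A, or over-acylation. The fallback uses known chemistry, sets out from 12 and comes back at 18.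
- 12 is desymmetrised by the established isothiourea-catalysed acylation with isobutyric anhydride (HyperBTM antipode chosen so that the oxygen left free is the future O1', iPr2NEt, CHCl3, 0 °C). This gives (P)-2-(4,7-dimethoxy-5-methyl-2-oxo-2H-chromen-6-yl)-3-hydroxy-5-methylphenyl 2-methylpropanoate F1. The descriptor is P only because the CIP ranking of the two ortho carbons of ring C is swapped; the spatial sense is that of (M)-18.
- Steglich esterification of the free OH with 13 (DCC, catalytic DMAP, CH2Cl2, 0 °C) gives (P)-tert-butyl 2-(4,7-dimethoxy-5-methyl-2-oxo-2H-chromen-6-yl)-5-methyl-3-[(2-methylpropanoyl)oxy]phenyl malonate F2.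
- P2O5/MeSO3H at 40–50 °C cleaves the tert-butyl ester and closes ring D. The product is (M)-4'-hydroxy-4,7-dimethoxy-5,5'-dimethyl-2,2'-dioxo-2H,2'H-[6,8'-bichromen]-7'-yl 2-methylpropanoate F3.
- K2CO3/MeOH at 0 °C removes the isobutyrate and delivers 18.

Step 5 could fail because the hindered 2-aryl dione may dehydrogenate slowly or disproportionate over Pd/C at 190 °C. The fallback sets out from 11 and comes back at 12.
- Instead of direct catalytic dehydrogenation, 11 is first taken to the diene oxidation pattern with TMSOTf/Et3N (CH2Cl2, 0 °C). This gives racemic 6-[4-methyl-2,6-bis(trimethylsilyloxy)cyclohexa-1,5-dien-1-yl]-4,7-dimethoxy-5-methyl-2H-chromen-2-one F4.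
- DDQ (1.05 equiv, CH2Cl2, 20 °C) aromatises this cyclohexadiene readily. The product is 6-[4-methyl-2,6-bis(trimethylsilyloxy)phenyl]-4,7-dimethoxy-5-methyl-2H-chromen-2-one F5.
- Dilute HCl in THF/water removes both silyl groups and gives 12.

Step 4 could fail because it couples a di-ortho-substituted, electron-rich bromide with a weakly nucleophilic stabilised enolate. The fallback sets out from 9 and comes back at 12, bypassing 11 and therefore also step 5.
- Ring C is brought in already aromatic. Orcinol is protected (MOMCl, iPr2NEt, CH2Cl2) as 1,3-bis(methoxymethoxy)-5-methylbenzene F6.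
- F6 is lithiated between the two oxygens (n-BuLi, THF, 0 °C) and quenched with 2-isopropoxy-4,4,5,5-tetramethyl-1,3,2-dioxaborolane. This gives 2-[2,6-bis(methoxymethoxy)-4-methylphenyl]-4,4,5,5-tetramethyl-1,3,2-dioxaborolane F7.
- Suzuki–Miyaura coupling with 9 (Pd(OAc)2, SPhos, K3PO4, toluene/water, 100 °C) gives 6-[2,6-bis(methoxymethoxy)-4-methylphenyl]-4,7-dimethoxy-5-methyl-2H-chromen-2-one F8.
- HCl in MeOH at 40 °C removes both acetals and gives 12.

**Further compounds**
F1 | step 6 | (P)-2-(4,7-dimethoxy-5-methyl-2-oxo-2H-chromen-6-yl)-3-hydroxy-5-methylphenyl 2-methylpropanoate | COc1cc2oc(=O)cc(OC)c2c(C)c1-c1c(O)cc(C)cc1OC(=O)C(C)C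
F2 | step 6 | (P)-tert-butyl 2-(4,7-dimethoxy-5-methyl-2-oxo-2H-chromen-6-yl)-5-methyl-3-[(2-methylpropanoyl)oxy]phenyl malonate | COc1cc2oc(=O)cc(OC)c2c(C)c1-c1c(OC(=O)C(C)C)cc(C)cc1OC(=O)CC(=O)OC(C)(C)C
F3 | step 6 | (M)-4'-hydroxy-4,7-dimethoxy-5,5'-dimethyl-2,2'-dioxo-2H,2'H-[6,8'-bichromen]-7'-yl 2-methylpropanoate | COc1cc2oc(=O)cc(OC)c2c(C)c1-c1c(OC(=O)C(C)C)cc(C)c2c(O)cc(=O)oc12
F4 | step 5 | 6-[4-methyl-2,6-bis(trimethylsilyloxy)cyclohexa-1,5-dien-1-yl]-4,7-dimethoxy-5-methyl-2H-chromen-2-one (racemic) | COc1cc2oc(=O)cc(OC)c2c(C)c1C1=C(O[Si](C)(C)C)CC(C)C=C1O[Si](C)(C)C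
F5 | step 5 | 6-[4-methyl-2,6-bis(trimethylsilyloxy)phenyl]-4,7-dimethoxy-5-methyl-2H-chromen-2-one | COc1cc2oc(=O)cc(OC)c2c(C)c1-c1c(O[Si](C)(C)C)cc(C)cc1O[Si](C)(C)C
F6 | step 4 | 1,3-bis(methoxymethoxy)-5-methylbenzene | COCOc1cc(C)cc(OCOC)c1
F7 | step 4 | 2-[2,6-bis(methoxymethoxy)-4-methylphenyl]-4,4,5,5-tetramethyl-1,3,2-dioxaborolane | COCOc1cc(C)cc(OCOC)c1B1OC(C)(C)C(C)(C)O1
F8 | step 4 | 6-[2,6-bis(methoxymethoxy)-4-methylphenyl]-4,7-dimethoxy-5-methyl-2H-chromen-2-one | COCOc1cc(C)cc(OCOC)c1-c1c(OC)cc2oc(=O)cc(OC)c2c1C
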